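The route builds ring A first and closes ring B last by an intramolecular Diels–Alder reaction (decalin numbering: ring A C1–C5, C10; ring B C5–C10; C11 formyl, C12 ester carbon). The key step exploits the 1,4-relationship between the oxygen on C1 and C11 on C9: esterifying O1 with methyl hydrogen acetylenedicarboxylate tethers C11–C9≡C8–C12 to the C10=C5–C6=C7 diene of a 3-vinylcyclohexenol. One thermal step forms C7–C8 and C9–C10, sets quaternary C10 cis to O1 and distinguishes C11 (lactone) from C12 (methyl ester). Ring A comes from an enantioselective ketone allylation and a chloronium-triggered semipinacol shift that sets C3–Cl and quaternary C4 together.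

Key step: step 11

Remark (numbering): α is the face opposite the C10 methyl group, β the face that carries it; the target has 1α-OH, 3β-Cl, 4β-Me, 4α-side chain, 5α-H, 9β-CHO and 10β-Me.
Remark (assumption): the facial sense of the two ligand-controlled steps (1 and 7) is assigned from the usual transition-state models; if either runs the other way, the mirror-image ligand is used.

Step 1
Reactants: 1 2-methylcyclohex-2-en-1-one
Product: 2 (S)-1-allyl-2-methylcyclohex-2-en-1-ol
Conditions: Ti(OiPr)4 (20 mol %), (S)-BINOL (20 mol %), i-PrOH, Sn(CH2CH=CH2)4, CH2Cl2, rt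
Reagents that add atoms: tetraallylstannane C=CC[Sn](CC=C)(CC=C)CC=C
Why: Catalytic enantioselective 1,2-allylation of a ketone with the Ti(OiPr)4–BINOL catalyst, a reaction type established for 2-substituted cyclohexenones, should set the tertiary carbinol whose configuration is relayed to C3 and C4 in step 2.

Step 2
Reactants: 2 (S)-1-allyl-2-methylcyclohex-2-en-1-ol
Product: 3 (2S,3S)-2-allyl-3-chloro-2-methylcyclohexan-1-one
Conditions: N-chlorosuccinimide, Ph3P=S (10 mol %), CH2Cl2, −20 °C
Reagents that add atoms: N-chlorosuccinimide O=C1CCC(=O)N1Cl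
Why: Halonium-induced semipinacol rearrangement, in which the chloronium ion forms on the ring alkene anti to the pseudoaxial allyl group and the allyl group then shifts to the tertiary cationic carbon, should place Cl (C3) trans to allyl (C4) and needs the allyl shift to outrun epoxide formation and ring contraction.

Step 3
Reactants: 3 (2S,3S)-2-allyl-3-chloro-2-methylcyclohexan-1-one
Product: 5 (2S,3S)-2-allyl-3-chloro-2,6-dimethylcyclohexan-1-one (C6 epimers), via lithium enolate 4 (not isolated)
Conditions: LiN(i-Pr)2, THF, −78 °C; MeI, −78 to −20 °C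
Reagents that add atoms: iodomethane CI
Why: Enolate alkylation at the only enolisable α-carbon introduces the future C10 methyl group, and the new centre becomes sp2 in step 4 so its configuration does not matter.

Step 4
Reactants: 5 (2S,3S)-2-allyl-3-chloro-2,6-dimethylcyclohexan-1-one
Product: 6 (5S,6S)-6-allyl-5-chloro-2,6-dimethylcyclohex-2-en-1-one
Conditions: IBX, DMSO, 65 °C
Reagents that add atoms: none
Why: IBX dehydrogenation of the ketone through its only possible enol should give mainly the endocyclic 2-methyl enone, the chloride being safe from elimination because the carbon between it and the carbonyl is quaternary.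

Step 5
Reactants: 6 (5S,6S)-6-allyl-5-chloro-2,6-dimethylcyclohex-2-en-1-one
Product: 7 (5S,6S)-6-allyl-5-chloro-1-ethynyl-2,6-dimethylcyclohex-2-en-1-ol (C1 epimers)
Conditions: HC≡CMgBr, CeCl3, THF, −78 to 0 °C; H2O quench
Reagents that add atoms: ethynylmagnesium bromide C#C[Mg]Br
Why: Cerium-mediated 1,2-addition of a small, weakly basic acetylide to the hindered enone should give the tertiary allylic–propargylic alcohol without γ-deprotonation next to the chloride, and the carbinol configuration is erased in step 6.

Step 6
Reactants: 7 (5S,6S)-6-allyl-5-chloro-1-ethynyl-2,6-dimethylcyclohex-2-en-1-ol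
Product: 8 (4S,5S)-4-allyl-5-chloro-3-ethynyl-2,4-dimethylcyclohex-2-en-1-one
Conditions: pyridinium chlorochromate (C5H5NH[CrO3Cl]), 4 Å molecular sieves, CH2Cl2, rt
Reagents that add atoms: none
Why: Babler–Dauben oxidative 1,3-transposition moves the oxygen to C1 and can only run through the ring allyl unit because the other carbinol substituent is an alkyne, which is why ethynyl and not vinyl was added in step 5.

Step 7
Reactants: 8 (4S,5S)-4-allyl-5-chloro-3-ethynyl-2,4-dimethylcyclohex-2-en-1-one
Product: 9 (1S,4S,5S)-4-allyl-5-chloro-3-ethynyl-2,4-dimethylcyclohex-2-en-1-ol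
Conditions: (R)-2-methyl-CBS-oxazaborolidine (20 mol %), catecholborane, toluene, −78 °C
Reagents that add atoms: none
Why: Corey–Bakshi–Shibata reduction under reagent control (α-methyl alkenyl arm as the large group) should set the C1 carbinol, and the neutral low-temperature conditions neither hydroborate the alkene and alkyne nor eliminate the now β-positioned chloride.

Step 8
Reactants: 9 (1S,4S,5S)-4-allyl-5-chloro-3-ethynyl-2,4-dimethylcyclohex-2-en-1-ol
Product: 10 (1S,4S,5S)-4-allyl-5-chloro-2,4-dimethyl-3-vinylcyclohex-2-en-1-ol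
Conditions: H2 (1 atm), Pd/CaCO3 poisoned with Pb(OAc)2, quinoline, EtOAc, rt
Reagents that add atoms: none
Why: Lindlar semihydrogenation of the terminal alkyne should give the 1,3-diene without reducing the alkenes or the C–Cl bond.

Step 9
Reactants: 11 methyl propiolate
Product: 13 4-methoxy-4-oxobut-2-ynoic acid, via lithium acetylide 12 (not isolated)
Conditions: LiN(i-Pr)2, THF, −78 °C; CO2; aq. HCl
Reagents that add atoms: carbon dioxide O=C=O
Why: Carboxylation of the lithium acetylide gives the half ester of acetylenedicarboxylic acid, the two-carbon unit that will carry C11 and C12.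

Step 10
Reactants: 10 (1S,4S,5S)-4-allyl-5-chloro-2,4-dimethyl-3-vinylcyclohex-2-en-1-ol; 13 4-methoxy-4-oxobut-2-ynoic acid
Product: 14 (1S,4S,5S)-4-allyl-5-chloro-2,4-dimethyl-3-vinylcyclohex-2-en-1-yl methyl but-2-ynedioate
Conditions: N,N'-dicyclohexylcarbodiimide, DMAP (5 mol %), CH2Cl2, −20 to 0 °C
Reagents that add atoms: none
Why: Steglich esterification of the secondary allylic alcohol attaches the dienophile to O1 without touching the C1 configuration.

Step 11
Reactants: 14 (1S,4S,5S)-4-allyl-5-chloro-2,4-dimethyl-3-vinylcyclohex-2-en-1-yl methyl but-2-ynedioate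
Product: 15 tricyclic lactone (C12 methyl ester; γ-lactone from C11 to the 1α-oxygen; C5=C6 and C8=C9; 3β-Cl, 4α-allyl, 4β-Me, 10β-Me)
Conditions: toluene (0.01 M), 2,6-di-tert-butyl-4-methylphenol, 110 °C
Reagents that add atoms: none
Why: Thermal intramolecular Diels–Alder reaction: the C10=C5–C6=C7 diene in its s-cis form adds suprafacially across the C9≡C8 triple bond of the doubly activated alkynoate in a concerted [4+2] transition state, forming the C7–C8 and C9–C10 σ bonds. The closest known reaction types are the ester-tethered intramolecular Diels–Alder reaction of dienyl alkynoates and the intermolecular addition of acetylenedicarboxylates to 2-vinylcyclohexenes with a fully substituted diene terminus. Ring B (six-membered carbocycle) closes as the cycloaddition ring itself, and the γ-lactone (O1–C11–C9–C10–C1) closes as the five-membered tether ring of a type 1 cycloaddition with a three-atom tether. The only new stereocentre, quaternary C10, is fixed by C1, because the tether can deliver C9 only to the diene face that carries O1, so the lactone is cis-fused and the C10 methyl group ends up trans to O1. The step needs facial and orientational control, both secured by the tether (C11 is forced onto C9 next to C10, C12 onto C8), and chemoselectivity for the diene over the isolated allyl group, which the alkynoate cannot engage thermally. A nonpolar solvent, high dilution and a radical inhibitor should keep ionisation of the allylic ester and intermolecular addition in check.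

Step 12
Reactants: 15 tricyclic lactone; 16 2-methylbut-3-en-2-ol
Product: 17 tricyclic lactone with the 4α-[(E)-4-hydroxy-4-methylpent-2-enyl] side chain (otherwise as 15)
Conditions: second-generation Hoveyda–Grubbs catalyst (5 mol %), 16 (10 equiv), CH2Cl2, 40 °C
Reagents that add atoms: none
Why: Olefin cross-metathesis of the only terminal alkene with a tertiary allylic alcohol partner should give the E-disubstituted alkene, the trisubstituted and tetrasubstituted ring alkenes being inert to the catalyst.

Step 13
Reactants: 17 tricyclic lactone with the complete side chain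
Product: 18 trans-fused lactone (5α-H; C8=C9 retained; otherwise as 17)
Conditions: Mn(dpm)3 (10 mol %), PhSiH3, t-BuOOH, i-PrOH, rt
Reagents that add atoms: none
Why: Metal-hydride hydrogen-atom-transfer hydrogenation should deliver H• to C6 of the only alkene that gives a tertiary radical and then give the C5 radical its hydrogen from the α face opposite the two axial methyl groups (trans ring fusion), while the E-1,2-disubstituted side-chain alkene and the electron-poor tetrasubstituted C8=C9 alkene react much more slowly.

Step 14
Reactants: 18 trans-fused lactone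
Product: 19 hydroxy Weinreb amide (C11 N-methoxy-N-methylamide, C12 methyl ester, C8=C9, free 1α-OH)
Conditions: MeNH(OMe)·HCl, Me3Al, CH2Cl2, 0 °C to rt
Reagents that add atoms: N,O-dimethylhydroxylamine hydrochloride CNOC.Cl
Why: Weinreb aminolysis of the α-alkylidene γ-lactone with the aluminium amide opens the tether and marks C11 as the carbonyl to be reduced, the hindered cross-conjugated methyl ester reacting more slowly.

Step 15
Reactants: 19 hydroxy Weinreb amide
Product: 20 bis(triethylsilyl) ether of 19 (at O1 and at the side-chain oxygen)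
Conditions: Et3SiOTf, 2,6-lutidine, CH2Cl2, −78 to 0 °C
Reagents that add atoms: triethylsilyl trifluoromethanesulfonate CC[Si](CC)(CC)OS(=O)(=O)C(F)(F)F
Why: Silylation of both hydroxyl groups blocks relactonisation and later lactol formation at O1 and removes the acidic protons before the enolate step.

Step 16
Reactants: 20 bis(triethylsilyl) ether
Product: 21 enal (C11 aldehyde on C9, C8=C9, C12 methyl ester, both silyl ethers kept)
Conditions: Cp2Zr(H)Cl, THF, rt
Reagents that add atoms: none
Why: Reduction of the Weinreb amide with Cp2Zr(H)Cl stops at the aldehyde through a stable zirconium hemiaminal and leaves esters untouched.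

Step 17
Reactants: 21 enal
Product: 23 bis(triethylsilyl) ether of the target (C7=C8, 9α-H, 9β-CHO), via potassium dienolate 22 (not isolated)
Conditions: KN(SiMe3)2, THF, −78 °C; AcOH, −78 °C
Reagents that add atoms: none
Why: Deconjugative protonation of a dienolate: γ-deprotonation at C7 followed by kinetic α-protonation at C9 from the α face opposite the C10 methyl group moves the alkene to C7=C8 and sets C9, and the 9β-formyl epimer should also be the more stable one because a 9α-formyl group would be syn-axial to the 1α-silyloxy group.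

Step 18
Reactants: 23 bis(triethylsilyl) ether of the target
Product: 24 CNP0167913.1, methyl (1R,4aR,5S,6S,8S,8aS)-6-chloro-1-formyl-8-hydroxy-5-[(E)-4-hydroxy-4-methylpent-2-en-1-yl]-5,8a-dimethyl-1,4,4a,5,6,7,8,8a-octahydronaphthalene-2-carboxylate
Conditions: HF·pyridine, pyridine, THF, 0 °C to rt
Reagents that add atoms: none
Why: Buffered fluoride desilylation frees both alcohols without base, so the epimerisable C9 centre should stay intact, and the 9β-aldehyde cannot close a lactol onto the 1α-hydroxyl for geometric reasons.

Compound list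
1 | 2-methylcyclohex-2-en-1-one | CC1=CCCCC1=O | starting material
2 | (S)-1-allyl-2-methylcyclohex-2-en-1-ol | C=CC[C@]1(O)C(C)=CCCC1 | intermediate
3 | (2S,3S)-2-allyl-3-chloro-2-methylcyclohexan-1-one | C=CC[C@@]1(C)C(=O)CCC[C@@H]1Cl | intermediate
4 | lithium enolate of 3 | C=CC[C@@]1(C)C([O-])=CCC[C@@H]1Cl.[Li+] | intermediate
5 | (2S,3S)-2-allyl-3-chloro-2,6-dimethylcyclohexan-1-one (C6 epimers) | C=CC[C@@]1(C)C(=O)C(C)CC[C@@H]1Cl | intermediate
6 | (5S,6S)-6-allyl-5-chloro-2,6-dimethylcyclohex-2-en-1-one | C=CC[C@@]1(C)C(=O)C(C)=CC[C@@H]1Cl | intermediate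
7 | (5S,6S)-6-allyl-5-chloro-1-ethynyl-2,6-dimethylcyclohex-2-en-1-ol (C1 epimers) | C=CC[C@@]1(C)C(O)(C#C)C(C)=CC[C@@H]1Cl | intermediate
8 | (4S,5S)-4-allyl-5-chloro-3-ethynyl-2,4-dimethylcyclohex-2-en-1-one | C=CC[C@@]1(C)C(C#C)=C(C)C(=O)C[C@@H]1Cl | intermediate
9 | (1S,4S,5S)-4-allyl-5-chloro-3-ethynyl-2,4-dimethylcyclohex-2-en-1-ol | C=CC[C@@]1(C)C(C#C)=C(C)[C@@H](O)C[C@@H]1Cl | intermediate
10 | (1S,4S,5S)-4-allyl-5-chloro-2,4-dimethyl-3-vinylcyclohex-2-en-1-ol | C=CC[C@@]1(C)C(C=C)=C(C)[C@@H](O)C[C@@H]1Cl | intermediate
11 | methyl propiolate | COC(=O)C#C | starting material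
12 | lithium 3-methoxy-3-oxoprop-1-yn-1-ide | COC(=O)C#[C-].[Li+] | intermediate
13 | 4-methoxy-4-oxobut-2-ynoic acid | COC(=O)C#CC(=O)O | intermediate
14 | (1S,4S,5S)-4-allyl-5-chloro-2,4-dimethyl-3-vinylcyclohex-2-en-1-yl methyl but-2-ynedioate | C=CC[C@@]1(C)C(C=C)=C(C)[C@@H](OC(=O)C#CC(=O)OC)C[C@@H]1Cl | intermediate
15 | tricyclic Diels–Alder lactone (C12 methyl ester, C11→O1 γ-lactone, C5=C6, C8=C9, 3β-Cl, 4α-allyl, 4β-Me, 10β-Me) | COC(=O)C1=C2C(=O)O[C@H]3C[C@H](Cl)[C@@](C)(CC=C)C(=CC1)[C@@]23C | intermediate
16 | 2-methylbut-3-en-2-ol | C=CC(C)(C)O | starting material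
17 | tricyclic lactone with 4α-[(E)-4-hydroxy-4-methylpent-2-enyl] side chain | COC(=O)C1=C2C(=O)O[C@H]3C[C@H](Cl)[C@@](C)(C/C=C/C(C)(C)O)C(=CC1)[C@@]23C | intermediate
18 | trans-fused lactone (5α-H, C8=C9) | COC(=O)C1=C2C(=O)O[C@H]3C[C@H](Cl)[C@@](C)(C/C=C/C(C)(C)O)[C@H](CC1)[C@@]23C | intermediate
19 | hydroxy Weinreb amide (C11 amide, C12 ester, C8=C9, 1α-OH) | COC(=O)C1=C(C(=O)N(C)OC)[C@@]2(C)[C@@H](O)C[C@H](Cl)[C@@](C)(C/C=C/C(C)(C)O)[C@@H]2CC1 | intermediate
20 | bis(triethylsilyl) ether of 19 | COC(=O)C1=C(C(=O)N(C)OC)[C@@]2(C)[C@@H](O[Si](CC)(CC)CC)C[C@H](Cl)[C@@](C)(C/C=C/C(C)(C)O[Si](CC)(CC)CC)[C@@H]2CC1 | intermediate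
21 | enal (C11 aldehyde, C8=C9), bis(triethylsilyl) ether | COC(=O)C1=C(C=O)[C@@]2(C)[C@@H](O[Si](CC)(CC)CC)C[C@H](Cl)[C@@](C)(C/C=C/C(C)(C)O[Si](CC)(CC)CC)[C@@H]2CC1 | intermediate
22 | potassium dienolate of 21 (C9=C11–O−, C7=C8) | COC(=O)C1=CC[C@H]2[C@](C)(C/C=C/C(C)(C)O[Si](CC)(CC)CC)[C@@H](Cl)C[C@H](O[Si](CC)(CC)CC)[C@]2(C)C1=C[O-].[K+] | intermediate
23 | bis(triethylsilyl) ether of the target | COC(=O)C1=CC[C@H]2[C@](C)(C/C=C/C(C)(C)O[Si](CC)(CC)CC)[C@@H](Cl)C[C@H](O[Si](CC)(CC)CC)[C@]2(C)[C@H]1C=O | intermediate
24 | CNP0167913.1 | COC(=O)C1=CC[C@H]2[C@](C)(C/C=C/C(C)(C)O)[C@@H](Cl)C[C@H](O)[C@]2(C)[C@H]1C=O | target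

Total step count: 18. Longest linear sequence: 17 (steps 1–8 and 10–18; step 9 is a one-step side branch).

Steps most likely to fail

Step 13. Chemoselectivity of the hydrogen-atom transfer may be lost: hydrogen may be delivered to the side-chain alkene or to the C8=C9 acceptor alkene, or hydrogen abstraction at the doubly allylic C7 may lead to oxidation. The fallback sets out from 15 and replaces hydrogen-atom transfer by heterogeneous hydrogenation after masking the allyl group. Lemieux–Johnson cleavage (OsO4 cat., NaIO4, 2,6-lutidine) of the terminal alkene gives the aldehyde F2, and HC(OMe)3 with pyridinium p-toluenesulfonate gives the dimethyl acetal F3. H2 over Pd/C reduces only C5=C6 from the α face to the trans-fused acetal F4, and aqueous acid releases the aldehyde F5. Ph3P=CH2 gives the terminal alkene F6, and cross-metathesis with 16 brings the route back at 18.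

Step 11. The allylic ester may ionise or eliminate on heating before the ester tether reaches its reactive conformer, or intermolecular addition may compete. The fallback sets out from 10 and runs the cycloaddition intermolecularly. Dimethyl acetylenedicarboxylate (toluene, 110 °C), directed by hydrogen bonding to the free 1α-hydroxyl, gives the hydroxy diester F1. Acid-catalysed lactonisation (TsOH) of O1 onto the C11 ester, which only the syn adduct can undergo, returns to the route at 15.

Step 17. Protonation of the dienolate may occur at C7 (back to the conjugated enal) or at C9 from the β face, or the aldehyde may undergo addition under the basic conditions. The fallback sets out from 21 and avoids the metal dienolate. Et3SiOTf and Et3N convert the enal into the silyl dienol ether F7. Low-temperature protodesilylation with HF·pyridine protonates C9 and removes the two silyl ethers, so that the route is rejoined at 24.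

Further compounds
F1 | step 11 | hydroxy diester from intermolecular cycloaddition (C11 and C12 methyl esters, C5=C6, C8=C9, free 1α-OH) | COC(=O)C1=C(C(=O)OC)[C@@]2(C)[C@@H](O)C[C@H](Cl)[C@@](C)(CC=C)C2=CC1
F2 | step 13 | tricyclic lactone with 4α-(2-oxoethyl) group (C5=C6, C8=C9) | COC(=O)C1=C2C(=O)O[C@H]3C[C@H](Cl)[C@@](C)(CC=O)C(=CC1)[C@@]23C
F3 | step 13 | dimethyl acetal of F2 | COC(=O)C1=C2C(=O)O[C@H]3C[C@H](Cl)[C@@](C)(CC(OC)OC)C(=CC1)[C@@]23C
F4 | step 13 | trans-fused (5α-H) dimethyl acetal | COC(=O)C1=C2C(=O)O[C@H]3C[C@H](Cl)[C@@](C)(CC(OC)OC)[C@H](CC1)[C@@]23C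
F5 | step 13 | trans-fused lactone with 4α-(2-oxoethyl) group | COC(=O)C1=C2C(=O)O[C@H]3C[C@H](Cl)[C@@](C)(CC=O)[C@H](CC1)[C@@]23C
F6 | step 13 | trans-fused lactone with 4α-allyl group | COC(=O)C1=C2C(=O)O[C@H]3C[C@H](Cl)[C@@](C)(CC=C)[C@H](CC1)[C@@]23C
F7 | step 17 | triethylsilyl dienol ether of 21 (C9=C11–OSiEt3, C7=C8) | COC(=O)C1=CC[C@H]2[C@](C)(C/C=C/C(C)(C)O[Si](CC)(CC)CC)[C@@H](Cl)C[C@H](O[Si](CC)(CC)CC)[C@]2(C)C1=CO[Si](CC)(CC)CC
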